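You are asked how much substrate has reacted in the flask at 3.0 min and what the pH is then, and the moment to watch is when the scavenger feed overtakes the reaction.

| flask | substrate | acid | scavenger | remark | time |
|---|---|---|---|---|---|
| ash | 0.13 M | 0.20 mM | 0.20 M (fed, over 3.0 min) | run made earlier |  |
| birch | 0.30 M | 0.20 mM | 0.20 M (fed, over 3.0 min) | run made earlier |  |
| flask | 0.20 M | 0.200 mM | 0.200 M (fed, over 3.0 min) |  | 3.0 min |

| run | time / s | substrate / % | target / % |
|---|---|---|---|
| ash | 10.0 | 85.6 | 9.4 |
| ash | 20.0 | 69.3 | 20.3 |
| ash | 50.0 | 43.9 | 47.8 |
| ash | 120 | 21.8 | 77.3 |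
| birch | 10.0 | 81.0 | 10.8 |
| birch | 20.0 | 63.6 | 19.8 |
| birch | 50.0 | 30.3 | 48.2 |
| birch | 120 | 10.4 | 80.5 |

(scatter of a reading: 1 percentage point)

- acid is the free proton; pH is minus the decimal logarithm of its molar concentration
- a reading of substrate is of its free form alone

- part of the substrate that has reacted at 3.0 min
- pH of the solution at 3.0 min

My chain starts from the last target reading of each run. Read as pseudo-first-order, the ash run gives 0.0124 s⁻¹ and the birch run 0.0136 s⁻¹, so I take 0.0130 s⁻¹, and the flask has 90.3 % reacted at the asked time. The weak link is that single constant, so I reforge it by carrying each run's value separately, which gives 89.3 % and 91.4 %: two estimates from the same first-order reading, not bounds on the answer.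

Scavenger arrives at 1.11 mM s⁻¹, while target starts at 2.60 mM s⁻¹, which is faster. The two rates meet when the substrate has fallen to 85.5 mM, at 65.4 s. This crossing time, the moment target is made just as fast as scavenger arrives, finds target leading the feed by 41.8 mM. Afterwards the feed gains, and its whole 0.200 M exceeds the 181 mM of target expected. If scavenger takes up what the reaction gives off, I expect the pH at the asked time close to its start, perhaps slightly under.

The forecast says 90 % and pH 3.7: “The catalyst therefore survives and pH stays near 3.70”.

The flask gives 92.0 % and pH 3.53, both within the forecast's margins.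

    substrate + weak acid ⇌ idle adduct, settled at all times (K = 15.3 M⁻¹)
    weak acid ⇌ conjugate base + acid, settled at all times (K = 5.00 × 10⁻⁶ M)
    substrate + acid → weak acid + acid + target (k = 36.8 M⁻¹ s⁻¹)
    substrate → weak acid + target (k = 0.00228 s⁻¹)
    weak acid + scavenger → scavenged by-product (k = 4.27 M⁻¹ s⁻¹)

In the flask, half of the acid-path turnover was done by 0.804 min, before the crossing time, and half of the scavenging by 1.45 min, after it; at 1.50 min weak acid stood at 0.0304 M, acid at 251 % of its charge and free scavenger at 4.34 %. By 3.00 min weak acid had fallen to 0.00542 M and acid to 146 %. The neighbour flask with 0.12 M of substrate has, by the same reckoning, its crossing time at 26.1 s with an estimated lead of 5.53 mM; it reached 87.9 % and ended with acid at 105 % of its charge.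

The runs were generated by integration for an exercise; noise was put on by code.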